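The runs come from a simulation from invented constants, noise included.

The vessel is closed, stirred and isothermal, and the recipes differ in their charge of starting material.

common to all: free catalyst 54 mM; impurity 22 mM

|  | starting material | remark | time |
|---|---|---|---|
| ash | 0.32 M | run made earlier |  |
| alder | 1.3 M | run made earlier |  |
| blue | 0.25 M |  | 30 h |
| amber | 0.40 M |  | 30 h |
| ochre | 0.60 M |  | 30 h |
| teal | 1.0 M |  | 30 h |

| run | time / h | target / % | starting material / % |
|---|---|---|---|
| ash | 1.33 | 21.0 | 69.2 |
| ash | 2.00 | 30.7 | 59.0 |
| ash | 3.00 | 44.4 | 47.2 |
| ash | 4.00 | 57.0 | 36.3 |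
| ash | 6.00 | 78.9 | 16.6 |
| ash | 10.0 | 97.9 | 1.3 |
| ash | 15.0 | 99.2 | 0.7 |
| alder | 1.33 | 6.1 | 87.6 |
| alder | 2.00 | 11.6 | 87.1 |
| alder | 3.00 | 15.8 | 80.2 |
| alder | 4.00 | 21.2 | 76.8 |
| alder | 6.00 | 28.1 | 68.3 |
| alder | 10.0 | 45.1 | 53.3 |
| alder | 15.0 | 63.0 | 36.0 |

(scatter of a reading: 1 percentage point)

- [target] at the end for blue, amber, ochre, teal, in this order
- how that number moves from the first to the last of them (rises, then falls / falls, then rises / hardly changes / falls all the way / rises all the way)

- "hardly changes" means that all values lie within two and a half points (for a concentration: within two and a half percent of the largest)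

**What does a larger charge buy in rate?** Not much. Ash makes target at 0.0386 M h⁻¹ between 2.00 h and 6.00 h, and alder at 0.0514 M h⁻¹ between 2.00 h and 15.0 h. I call the alder figure the pace, the target made per hour while starting material is plentiful. The alder charge is 4.06 times the ash charge, but its rate is 1.33 times the ash rate, so the order in starting material lies near zero.

**Then which concentration sets the rate?** I take it to be the catalyst holding substrate. At 2.00 h, ash is missing 10.3% of its charge, a reading of 33.0 mM. That reading is close to the 32.0 mM of catalyst left if each impurity removes one catalyst.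

**What does the pace say about teal?** The fraction converted is pace times time over charge, which reaches one at 19.5 h, or 65.0% of the time allowed.

**But the starting material thins towards the end. Where is that counted?** Ash shows the cost. The pace would finish ash by 6.23 h, yet ash reads 78.9% target at 6.00 h and 97.9% at 10.0 h, so these spaced readings show a lag of about 3.77 h. If teal lags as ash does, which is my assumption, my estimate for teal is 23.3 h, still shorter than 30 h.

**Your answer?** The whole charge becomes target: 0.25 M, 0.40 M, 0.60 M and 1.0 M, rising all the way.

The forecast gives 0.248 M, 0.397 M, 0.595 M and 0.96 M, with the number said to be rises all the way, on the ground that “Ash went essentially to completion, so nothing caps the yield”, and its teal stands below my whole charge.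

The flasks give 0.250 M, 0.400 M, 0.600 M and 1.00 M: the number rises all the way.

    2 catalyst intermediate B ⇌ resting dimer (K = 1100 M⁻¹, k = 33.0 M⁻¹ h⁻¹)
    catalyst intermediate A ⇌ catalyst intermediate B (K = 2.40, k = 1.60 h⁻¹)
    catalyst intermediate B → free catalyst + target (k = 110 h⁻¹)
    starting material + free catalyst → catalyst intermediate A (k = 37.0 M⁻¹ h⁻¹)
    free catalyst + impurity → spent catalyst (k = 160 M⁻¹ h⁻¹)

At 15.0 h, teal holds 48.3% of its catalyst as catalyst intermediate A and 9.94% as free catalyst. The pace puts teal at 77.1% of its charge by then, and teal stands at 76.9% target. For ochre, the pace reaches the whole charge at 11.7 h, and at 15.0 h ochre stands at 98.5% target with 0.721% starting material left.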